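**Retrosynthetic overview**
1. The last ring to close is the tetramethylcyclohexenedione ring. It is cut at the two bonds that leave the enol ether C=C(O) pair it shares with the dihydropyran, a formal (4+2) disconnection into a cyclic silyl ketene acetal of a δ-lactone (two carbons) and 2,2,4,4-tetramethylcyclobutane-1,3-dione (four carbons, after C–C cleavage).
2. Enabling feature: the ring segment C(=O)–CMe2–C(=O)–CMe2 is, atom for atom, the opened dimer of dimethylketene. The other two ring atoms are the α-carbon and the O-bearing carbon of the pyran enol ether, that is, a lactone at the ketene acetal oxidation level, nucleophilic at one carbon and electrophilic at the other.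
3. The δ-lactone comes by hydrolysis and decarboxylation from the oxa-Diels–Alder adduct of (−)-β-caryophyllene with isobutylidene Meldrum's acid (from isobutyraldehyde and Meldrum's acid); this cycloaddition sets the three new stereocenters.
4. Ring order: cyclobutane and nine-membered ring (chiral pool), then the dihydropyran (step 1), then the trione carbocycle (step 4, last).

Key step: step 4

Assumption: the cyclobutane ring-fusion carbons of the target have the configuration of natural (−)-β-caryophyllene, (1R,9S), so this commercial sesquiterpene is taken as the source of both carbocycles and of the absolute configuration.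

**Step 1**
Reactants: 1 (−)-β-caryophyllene (2 equiv); 2 isobutyraldehyde; 3 Meldrum's acid
Product: 5 oxa-Diels–Alder adduct (dihydropyran fused to a 2,2-dimethyl-1,3-dioxin-4-one), via isobutylidene Meldrum's acid 4 (not isolated)
Conditions: ethylenediammonium diacetate (10 mol %), MeCN, 25 → 45 °C
Reagents that add atoms: isobutyraldehyde (2), CC(C)C=O; Meldrum's acid (3), CC1(C)OC(=O)CC(=O)O1
Why: Domino Knoevenagel/inverse-electron-demand oxa-Diels–Alder reaction, in which alkylidene 4 (formed with loss of water), a strongly electron-poor 1-oxadiene of the same shape as the alkylidene cyclic 1,3-diones known to add to caryophyllene, should react at the strained trans-configured endocyclic alkene of 1 (not at the exocyclic methylene) with oxygen bonding to the methyl-bearing carbon, suprafacially (angular methyl anti to the ring-fusion hydrogen, trans-fused pyran) and on the exposed outer face of the major conformer (the face used in epoxidation to natural caryophyllene oxide), while the isopropyl-bearing center requires the oxadiene, with its isopropyl group pointing outward, to lie over the side of the alkene that carries the methyl group, a preference that is not secured, so the epimer at this carbon is to be expected and removed by chromatography.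

**Step 2**
Reactants: 5 oxa-Diels–Alder adduct
Product: 8 δ-lactone (tetrahydropyran-2-one trans-fused to the nine-membered ring), via acylketene 6 (not isolated), via carboxy lactone 7 (not isolated)
Conditions: H2O (10 equiv), pyridine, 110 °C
Reagents that add atoms: none
Why: Thermal retro-[4+2] fragmentation of the dioxinone expels acetone, water adds to acylketene 6, and the malonic-type half acid 7 loses CO2 on heating (standard dioxinone and Meldrum's acid chemistry), so water supplies only hydrogen to 8 and none of the pyran stereocenters, which are neither enolisable nor cleaved, is touched.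

**Step 3**
Reactants: 8 δ-lactone
Product: 9 cyclic tert-butyldimethylsilyl ketene acetal of lactone 8
Conditions: commercial LiN(i-Pr)2, THF, −78 °C; t-BuMe2SiCl, DMPU, −78 → 0 °C; pentane extraction, used without chromatography
Reagents that add atoms: tert-butyldimethylsilyl chloride, CC(C)(C)[Si](C)(C)Cl
Why: Kinetic enolisation of the lactone at its only acidic CH2 followed by O-silylation in the presence of DMPU is the standard route to cyclic silyl ketene acetals and touches no stereocenter.

**Step 4**
Reactants: 9 cyclic silyl ketene acetal; 10 2,2,4,4-tetramethylcyclobutane-1,3-dione (1.5 equiv)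
Product: 14 myrtucommulone K, via cyclobutanone adduct 11 (not isolated), via silyl enol ether 12 (not isolated), via silyl ketal 13 (not isolated)
Conditions: t-BuMe2SiOTf (20 mol %), 4 Å molecular sieves, CH2Cl2, no base, −78 → 0 °C; then Et3N, aqueous NaHCO3
Reagents that add atoms: 2,2,4,4-tetramethylcyclobutane-1,3-dione (10), CC1(C)C(=O)C(C)(C)C1=O
Why: Proposed new method: a formal (4+2) annulation of a lactone-derived silyl ketene acetal with a cyclobutane-1,3-dione under C–C cleavage, in which the silyl triflate activates one carbonyl group of 10 and the nucleophilic α-carbon of 9 adds in Mukaiyama aldol fashion to give 11, a 3-silyloxycyclobutanone that behaves as a donor–acceptor cyclobutane and opens by retro-aldol C–C cleavage, driven by release of the four-membered ring strain, to silyl enol ether 12 with the new ketone on the lactone α-carbon. The silyl triflate then activates the lactone carbonyl oxygen of this β-keto lactone, the tetrasubstituted enol carbon closes the six-membered carbocycle onto the resulting O-silyl dialkoxycarbenium carbon in a 6-(enolendo)-exo-trig, Mukaiyama–Claisen-type step that releases the silyl group of the enol ether as the triflate again and gives ketal 13, and E1cB-type loss of tert-butyldimethylsilanol across the α-carbon and the ketal carbon, completed by Et3N in the quench, gives the vinylogous ester 14. The closest known reaction types are the Lewis-acid-mediated formal [4+2] cycloadditions of 3-alkoxycyclobutanones with silyl enol ethers and the ring opening of 10 by nucleophiles to 2,2,4-trimethyl-3-oxopentanoyl derivatives. No stereocenter is created in the product, because the two sp3 carbons formed on the way to 13 become the enol ether double bond, and the three pyran and two cyclobutane stereocenters are not enolisable and are not touched. The step needs C- rather than O-attack in both bond formations (O-closure would give an ortho ester that reopens to the same cation), reaction at the ketene acetal rather than at the 1,1-disubstituted alkene (secured by the far higher nucleophilicity of the ketene acetal at −78 °C), retention of the doubly activated α-hydrogen until the ring is closed (no amine base is present during the reaction) and departure of the silyloxy group rather than of the tertiary ring oxygen (silanolate is the better leaving group, so the pyran C–O bond stays closed). The symmetry of 10 removes every regiochemical question, since both carbonyl groups and both cleavable ring bonds are equivalent.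

**Compound list**
1 | (−)-β-caryophyllene, (1R,4E,9S)-4,11,11-trimethyl-8-methylidenebicyclo[7.2.0]undec-4-ene | C=C1CC/C=C(\C)CC[C@@H]2[C@@H]1CC2(C)C | starting material
2 | isobutyraldehyde (2-methylpropanal) | CC(C)C=O | starting material
3 | Meldrum's acid (2,2-dimethyl-1,3-dioxane-4,6-dione) | CC1(C)OC(=O)CC(=O)O1 | starting material
4 | 2,2-dimethyl-5-(2-methylpropylidene)-1,3-dioxane-4,6-dione | CC(C)C=C1C(=O)OC(C)(C)OC1=O | intermediate
5 | oxa-Diels–Alder adduct: 3,4-dihydro-2H-pyran trans-fused to the nine-membered ring (ring O on the methyl-bearing carbon, angular methyl anti to the ring-fusion H, isopropyl cis to the angular methyl), its C=C(O) being part of a fused 2,2-dimethyl-1,3-dioxin-4-one | C=C1CC[C@H]2[C@@H](C(C)C)C3=C(O[C@]2(C)CC[C@@H]2[C@@H]1CC2(C)C)OC(C)(C)OC3=O | intermediate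
6 | acylketene: δ-lactone of the same skeleton carrying a ketene (C=C=O) at the α-carbon | C=C1CC[C@H]2[C@@H](C(C)C)C(=C=O)C(=O)O[C@]2(C)CC[C@@H]2[C@@H]1CC2(C)C | intermediate
7 | α-carboxy δ-lactone (α-carbon configuration undefined) | C=C1CC[C@H]2[C@@H](C(C)C)C(C(=O)O)C(=O)O[C@]2(C)CC[C@@H]2[C@@H]1CC2(C)C | intermediate
8 | δ-lactone: tetrahydropyran-2-one trans-fused to the nine-membered ring, ring O on the methyl-bearing quaternary carbon, CH(i-Pr) at the β-position, CH2 at the α-position, configuration as in 5 | C=C1CC[C@H]2[C@@H](C(C)C)CC(=O)O[C@]2(C)CC[C@@H]2[C@@H]1CC2(C)C | intermediate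
9 | cyclic silyl ketene acetal of 8: 6-(tert-butyldimethylsilyloxy)-3,4-dihydro-2H-pyran, configuration as in 8 | C=C1CC[C@H]2[C@@H](C(C)C)C=C(O[Si](C)(C)C(C)(C)C)O[C@]2(C)CC[C@@H]2[C@@H]1CC2(C)C | intermediate
10 | 2,2,4,4-tetramethylcyclobutane-1,3-dione (dimethylketene dimer) | CC1(C)C(=O)C(C)(C)C1=O | starting material
11 | cyclobutanone adduct: lactone 8 carrying a 1-(tert-butyldimethylsilyloxy)-2,2,4,4-tetramethyl-3-oxocyclobutyl group at the α-carbon (α-carbon configuration undefined) | C=C1CC[C@H]2[C@@H](C(C)C)C(C(=O)O[C@]2(C)CC[C@@H]2[C@@H]1CC2(C)C)C3(O[Si](C)(C)C(C)(C)C)C(C)(C)C(=O)C3(C)C | intermediate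
12 | ring-opened silyl enol ether: lactone 8 carrying a 2,2,4-trimethyl-3-(tert-butyldimethylsilyloxy)pent-3-enoyl group at the α-carbon | C=C1CC[C@H]2[C@@H](C(C)C)C(C(=O)O[C@]2(C)CC[C@@H]2[C@@H]1CC2(C)C)C(=O)C(C)(C)C(O[Si](C)(C)C(C)(C)C)=C(C)C | intermediate
13 | silyl ketal: saturated precursor of 14 with H at the α-carbon and OSi(t-Bu)Me2 on the O-bearing carbon (both transient centers undefined) | C=C1CC[C@H]2[C@@H](C(C)C)C3C(O[Si](C)(C)C(C)(C)C)(O[C@]2(C)CC[C@@H]2[C@@H]1CC2(C)C)C(C)(C)C(=O)C(C)(C)C3=O | intermediate
14 | myrtucommulone K (caryophyllane numbering: 1R,4R,5S,9S; isopropyl-bearing carbon R) | C=C1CC[C@H]2[C@@H](C(C)C)C3=C(O[C@]2(C)CC[C@@H]2[C@@H]1CC2(C)C)C(C)(C)C(=O)C(C)(C)C3=O | target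

Total step count: 4
Longest linear sequence: 4 steps (from 1)

**Steps most likely to fail**

Step 4. The cascade may stall after the first C–C bond: the silyl group can leave the O-silylated lactone before the hindered enol carbon closes the ring, so that the sequence ends at the open-chain acyl lactone. Addition to the hindered carbonyl group may also be slow enough for protodesilylation of the ketene acetal to take over. The fallback uses known chemistry, still closes the carbocycle last, sets out from 1 (with 2 and 10) and comes back at 14. Dione 10 is opened by LiCH2CO2Me (2 equiv, from methyl acetate and LiN(i-Pr)2, THF, −78 °C → rt), a Claisen-type acylation that is the carbon counterpart of the well-known alcoholysis of 10, to give methyl 4,4,6-trimethyl-3,5-dioxoheptanoate F1. Knoevenagel condensation with 2 (piperidinium acetate, CH2Cl2, loss of water) gives methyl 2-(2-methylpropylidene)-4,4,6-trimethyl-3,5-dioxoheptanoate F2. Its keto-oxadiene should add to the ring alkene of 1 (toluene, 80–110 °C) in an oxa-Diels–Alder reaction to the dihydropyran ester F3, which carries CO2Me on the enol ether α-carbon and the CMe2–C(=O)–CHMe2 chain on the O-bearing carbon. Dieckmann-type closure (LiN(SiMe3)2, THF, −78 → 0 °C), in which the enolate of the only enolisable position, the isopropyl ketone, attacks the ester and methanol is lost, then gives 14.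

Step 1. Poor endo/exo selectivity at the isopropyl-bearing carbon is the main concern; competing addition of a second Meldrum's acid to 4 is a further one. The fallback sets this center by substrate-controlled hydride delivery; it sets out from 1 and comes back at 8. Isobutyronitrile oxide F4, generated from commercial isobutyraldoxime with PhI(OAc)2 in MeOH in the presence of 1, should add to the strained ring alkene on the same outer face, with oxygen at the methyl-bearing carbon, to give isoxazoline F5. Mo(CO)6 in wet MeCN at 80 °C cleaves the N–O bond and the imine hydrolyses (loss of ammonia) to β-hydroxy ketone F6. The tertiary alcohol is esterified with diethylphosphonoacetic acid (DCC, DMAP, CH2Cl2) to phosphonoacetate F7, and intramolecular Horner–Wadsworth–Emmons olefination (LiCl, i-Pr2NEt, MeCN) gives the β-isopropyl α,β-unsaturated δ-lactone F8. Conjugate reduction with [(Ph3P)CuH]6 (catalytic) and PhSiH3 in toluene, then aqueous NH4F, should deliver hydride to the β-carbon from the face opposite the angular methyl and the neighbouring ring methylene, giving 8.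

Step 2. At the temperature needed for cycloreversion in a hot aqueous medium, ionisation of the tertiary alkyl–oxygen bond of the lactone (with transannular participation of the methylene) or retro-cycloaddition may compete with decarboxylation. The fallback separates ketene trapping from decarboxylation; it sets out from 5 and comes back at 8. Thermolysis of 5 in dry toluene with allyl alcohol (110 °C) expels acetone and traps acylketene 6 as the allyl α-carboxylate lactone F9. Deallylation with Pd(PPh3)4 (zerovalent palladium), HCO2H and Et3N in THF at room temperature gives acid 7 under neutral conditions, and brief warming in pyridine (90 °C) decarboxylates it to 8.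

**Further compounds**
F1 | step 4 | methyl 4,4,6-trimethyl-3,5-dioxoheptanoate | COC(=O)CC(=O)C(C)(C)C(=O)C(C)C
F2 | step 4 | methyl 2-(2-methylpropylidene)-4,4,6-trimethyl-3,5-dioxoheptanoate (E/Z mixture) | COC(=O)C(=CC(C)C)C(=O)C(C)(C)C(=O)C(C)C
F3 | step 4 | dihydropyran ester: pyran of 14 with CO2Me on the enol ether α-carbon and a 1,1,3-trimethyl-2-oxobutyl chain on the O-bearing carbon | C=C1CC[C@H]2[C@@H](C(C)C)C(C(=O)OC)=C(O[C@]2(C)CC[C@@H]2[C@@H]1CC2(C)C)C(C)(C)C(=O)C(C)C
F4 | step 1 | isobutyronitrile oxide | CC(C)C#[N+][O-]
F5 | step 1 | isoxazoline fused to the nine-membered ring (O on the methyl-bearing carbon, C(i-Pr)=N on the adjacent CH) | C=C1CC[C@H]2C(C(C)C)=NO[C@]2(C)CC[C@@H]2[C@@H]1CC2(C)C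
F6 | step 1 | β-hydroxy ketone (tertiary alcohol next to the CH carrying the isobutyryl group) | C=C1CC[C@@H](C(=O)C(C)C)[C@](C)(O)CC[C@@H]2[C@@H]1CC2(C)C
F7 | step 1 | diethylphosphonoacetate ester of F6 | C=C1CC[C@@H](C(=O)C(C)C)[C@](C)(OC(=O)CP(=O)(OCC)OCC)CC[C@@H]2[C@@H]1CC2(C)C
F8 | step 1 | β-isopropyl α,β-unsaturated δ-lactone (5,6-dihydro-2H-pyran-2-one fused to the nine-membered ring) | C=C1CC[C@H]2C(C(C)C)=CC(=O)O[C@]2(C)CC[C@@H]2[C@@H]1CC2(C)C
F9 | step 2 | allyl ester of carboxy lactone 7 (α-carbon configuration undefined) | C=C1CC[C@H]2[C@@H](C(C)C)C(C(=O)OCC=C)C(=O)O[C@]2(C)CC[C@@H]2[C@@H]1CC2(C)C
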